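**Retrosynthetic overview**

1. Endgame: the hydroperoxide comes from an isopropenyl group (cobalt/O2/silane), the isopropenyl group from the tertiary carbinol, the C5 phenol from its methyl ether and the C6 alkenyl group from a C6 bromide, all on a 6-bromo-5,7-dimethoxy tetracycle.
2. Key disconnection: the C4–C4a bond of pyranone ring C, formed by intramolecular Friedel–Crafts acylation of a ring-D enol aryl ether acid (ring-A aryloxy group on C2, carboxyl on C3).
3. Feature (flavone numbering; ring A = C4a–C8a, ring C = O1/C2–C4, ring B = C1'–C6', oxepine ring D = C2, C3, CH2, CH, O, C2', C1'): the ring-A block 4-bromo-3,5-dimethoxyphenol has a mirror plane through its C1 and C4, so both carbons ortho to the future O1 are the same C4a, and ring D holds the O1 aryloxy group and the C3 carboxyl cis across C2=C3.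
4. The acid comes from a ring-D enol triflate and the phenol (C–O coupling), the triflate from a benzoxepinone β-keto ester (Dieckmann), and its diester from opening of a Shi (R)-epoxide by a salicylate phenoxide with inversion, which sets the single S stereocentre.
5. Ring order: B (bought) → D (step 6) → A attached (step 8) → C (step 10).

Key step: step 10

Assumption: the D-fructose-derived Shi ketone is taken to epoxidise R–CH=C(CH3)2 alkenes on the face that gives the (R)-epoxide, as for other trisubstituted alkenes; if the sense proved opposite, the enantiomeric ketone would be used with no other change.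

**Route**

Step 1
Reactants: 1 5-methylhex-4-enoic acid
Product: 2 tert-butyl 5-methylhex-4-enoate
Conditions: Me2NCH(Ot-Bu)2, toluene, 80 °C
Reagents that add atoms: N,N-dimethylformamide di-tert-butyl acetal, CN(C)C(OC(C)(C)C)OC(C)(C)C
Why: Acetal-mediated esterification under neutral conditions avoids the acid that would lactonise the trisubstituted alkene onto the carboxyl group, and the tert-butyl ester resists alkoxide attack in steps 4 and 6 and is later removed without base.

Step 2
Reactants: 2 tert-butyl 5-methylhex-4-enoate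
Product: 3 tert-butyl 3-[(2R)-3,3-dimethyloxiran-2-yl]propanoate
Conditions: D-fructose-derived Shi ketone (30 mol %), KHSO5 (Oxone, 2KHSO5·KHSO4·K2SO4), K2CO3, Bu4NHSO4, MeCN/CH2(OMe)2/aq. Na2B4O7 buffer (pH 10.5), 0 °C
Reagents that add atoms: potassium peroxymonosulfate, [K+].[O-]S(=O)(=O)OO
Why: Shi epoxidation, in which the chiral dioxirane transfers oxygen to the electron-rich trisubstituted alkene through a spiro transition state and should set the secondary epoxide carbon as R, the ester being inert.

Step 3
Reactants: 4 methyl 2,4-dihydroxybenzoate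
Product: 5 methyl 2-hydroxy-4-(triisopropylsilyloxy)benzoate
Conditions: i-Pr3SiCl (1.05 equiv), imidazole, DMF, 0 °C to rt
Reagents that add atoms: triisopropylsilyl chloride, CC(C)[Si](Cl)(C(C)C)C(C)C
Why: Phenol silylation should be selective for the more acidic, unhindered 4-hydroxyl because the 2-hydroxyl is hydrogen-bonded to the ester carbonyl.

Step 4
Reactants: 3 tert-butyl 3-[(2R)-3,3-dimethyloxiran-2-yl]propanoate (1.5 equiv); 5 methyl 2-hydroxy-4-(triisopropylsilyloxy)benzoate
Product: 6 tert-butyl (4S)-5-hydroxy-4-[2-(methoxycarbonyl)-5-(triisopropylsilyloxy)phenoxy]-5-methylhexanoate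
Conditions: Cs2CO3 (0.3 equiv), anhydrous DMF, 80 °C
Reagents that add atoms: none
Why: Base-mediated SN2 opening of a trisubstituted epoxide by a phenoxide should occur at the secondary carbon with inversion (R to S, the configuration of the target), while the catalytic base, the anhydrous medium and the bulk of the silyl group should spare the aryl silyl ether and the tert-butyl ester should not lactonise with the new tertiary hydroxyl.

Step 5
Reactants: 6 tert-butyl (4S)-5-hydroxy-4-[2-(methoxycarbonyl)-5-(triisopropylsilyloxy)phenoxy]-5-methylhexanoate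
Product: 7 tert-butyl (4S)-4-[2-(methoxycarbonyl)-5-(triisopropylsilyloxy)phenoxy]-5-methyl-5-(triethylsilyloxy)hexanoate
Conditions: Et3SiOTf, 2,6-lutidine, CH2Cl2, −78 to 0 °C
Reagents that add atoms: triethylsilyl trifluoromethanesulfonate, CC[Si](CC)(CC)OS(=O)(=O)C(F)(F)F
Why: Silylation of the tertiary alcohol with a silyl triflate and a hindered pyridine masks the hydroxyl so that its alkoxide cannot attack either ester in step 6 or be sulfonylated in step 7.

Step 6
Reactants: 7 tert-butyl (4S)-4-[2-(methoxycarbonyl)-5-(triisopropylsilyloxy)phenoxy]-5-methyl-5-(triethylsilyloxy)hexanoate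
Product: 8 tert-butyl (2S)-5-oxo-2-[2-(triethylsilyloxy)propan-2-yl]-8-(triisopropylsilyloxy)-2,3,4,5-tetrahydro-1-benzoxepine-4-carboxylate (C4 epimers and enol tautomer)
Conditions: LiN(SiMe3)2 (2.2 equiv), THF, −78 to 0 °C; then AcOH
Reagents that add atoms: none
Why: Dieckmann condensation, in which the lithium enolate of the tert-butyl ester (the only enolisable ester) attacks the aryl methyl ester to close the seven-membered ring D, driven by deprotonation of the β-keto ester, with the stereocentre γ to the enolate carbon and so unable to epimerise or eliminate.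

Step 7
Reactants: 8 tert-butyl (2S)-5-oxo-2-[2-(triethylsilyloxy)propan-2-yl]-8-(triisopropylsilyloxy)-2,3,4,5-tetrahydro-1-benzoxepine-4-carboxylate
Product: 9 tert-butyl (2S)-2-[2-(triethylsilyloxy)propan-2-yl]-5-(trifluoromethanesulfonyloxy)-8-(triisopropylsilyloxy)-2,3-dihydro-1-benzoxepine-4-carboxylate
Conditions: KN(SiMe3)2, THF, −78 °C; PhNTf2, −78 to 0 °C
Reagents that add atoms: N-phenylbis(trifluoromethanesulfonimide), O=S(=O)(N(c1ccccc1)S(=O)(=O)C(F)(F)F)C(F)(F)F
Why: O-sulfonylation of the β-keto ester enolate gives the enol triflate, whose double-bond geometry is fixed by ring D.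

Step 8
Reactants: 9 enol triflate; 10 4-bromo-3,5-dimethoxyphenol (1.05 equiv)
Product: 11 tert-butyl (2S)-5-(4-bromo-3,5-dimethoxyphenoxy)-2-[2-(triethylsilyloxy)propan-2-yl]-8-(triisopropylsilyloxy)-2,3-dihydro-1-benzoxepine-4-carboxylate
Conditions: Pd2(dba)3 (2.5 mol %), 2-(di-tert-butylphosphino)biphenyl (10 mol %), K3PO4, toluene, 80 °C
Reagents that add atoms: none
Why: Palladium-catalysed C–O cross-coupling of an enol triflate with a phenol, in which oxidative addition of zerovalent palladium into the electron-poor vinyl C–OTf bond should be much faster than into the electron-rich, di-ortho-methoxy aryl bromide and the bulky biaryl phosphine promotes C–O reductive elimination.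

Step 9
Reactants: 11 aryl enol ether tert-butyl ester
Product: 12 (2S)-5-(4-bromo-3,5-dimethoxyphenoxy)-2-(2-hydroxypropan-2-yl)-8-(triisopropylsilyloxy)-2,3-dihydro-1-benzoxepine-4-carboxylic acid
Conditions: CF3CO2H/CH2Cl2 (1:4), anisole, 0 °C to rt; aqueous work-up
Reagents that add atoms: none
Why: Acidolysis cleaves the tert-butyl ester with loss of isobutene (anisole traps the cation) and removes the tertiary triethylsilyl ether, whereas the aryl triisopropylsilyl ether and the ester-conjugated enol ether should survive anhydrous acid, so no base touches the β-aryloxyacrylate.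

Step 10
Reactants: 12 ring-D enol ether acid
Product: 15 (S)-6-bromo-5,7-dimethoxy-4'-(triisopropylsilyloxy)flavone bridged from C3 to the C2' oxygen by CH2–CH[C(CH3)2OH] (ring D), via mixed trifluoroacetic anhydride 13 (not isolated), via tetracyclic trifluoroacetate 14 (not isolated)
Conditions: 12 added to (CF3CO)2O (5 equiv), CH2Cl2, 0 °C to rt; evaporate; K2CO3 (0.2 equiv), MeOH, 0 °C
Reagents that add atoms: none
Why: Trifluoroacetic anhydride acylates the tertiary hydroxyl and converts the C3 carboxylic acid into mixed anhydride 13, which reacts as an acylium ion with the ring-A carbon ortho to the enol-ether oxygen and para to a methoxy group, and proton loss forms the C4–C4a bond. The closest known reaction type is the acid-mediated cyclisation of 3-aryloxyacrylic (β-aryloxycinnamic) acids to chromones and flavones, together with the trifluoroacetic anhydride cyclisation of 2-aryloxybenzoic acids to xanthones. Ring C closes as a six-membered ring by intramolecular electrophilic aromatic substitution, the aryloxy group and the carboxyl being held cis on C2=C3 by ring D. No stereocentre is formed, and the S centre, which bears no acidic hydrogen and sits next to a trifluoroacetate that is slow to ionise because of the adjacent ether oxygen, should be unchanged. The two ortho carbons of the symmetric ring A are equivalent, so no regiocontrol is needed, and ring A with three donor oxygens should outcompete ring B, whose only reachable carbon C6' is meta to both of its oxygens and would give a five-membered ketone. Acylation of the tertiary hydroxyl by the excess anhydride blocks lactonisation, and brief methanolysis then frees the carbinol without harming the aryl silyl ether.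

Step 11
Reactants: 15 6-bromo tetracycle; 16 (E)-3-methylbut-1-enylboronic acid pinacol ester
Product: 17 (S)-5,7-dimethoxy-6-[(E)-3-methylbut-1-enyl] tetracycle with the tertiary carbinol and the C4' triisopropylsilyl ether
Conditions: Pd(OAc)2 (5 mol %), SPhos (10 mol %), K3PO4, toluene/H2O, 90 °C
Reagents that add atoms: none
Why: Suzuki–Miyaura coupling with a dialkylbiaryl phosphine suited to the electron-rich, di-ortho-substituted C6–Br bond, the alkenyl boronate transferring with retention of its E geometry.

Step 12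
Reactants: 17 5,7-dimethoxy-6-alkenyl tetracycle
Product: 18 (S)-5-hydroxy-7-methoxy-6-[(E)-3-methylbut-1-enyl] tetracycle with the tertiary carbinol and the C4' triisopropylsilyl ether
Conditions: MgI2·OEt2, THF, 50 °C; then dilute aq. HCl, 0 °C
Reagents that add atoms: none
Why: Chelation-controlled ether cleavage, in which MgI2 binds the C4 carbonyl and the peri C5 methoxy oxygen and iodide removes that methyl group by SN2, leaving the C7 methyl ether, the silyl ether and the alkene untouched.

Step 13
Reactants: 18 5-hydroxy tetracycle with the tertiary carbinol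
Product: 19 (S)-5-hydroxy-7-methoxy-6-[(E)-3-methylbut-1-enyl] tetracycle with an isopropenyl group on the ring-D stereocentre
Conditions: Burgess reagent, toluene, 60 °C
Reagents that add atoms: none
Why: Burgess dehydration proceeds through a sulfamate ester and syn elimination, which should take a methyl hydrogen and give the isopropenyl group and not the enol ether, while the chelated C5 hydroxyl is unreactive and the stereocentre is untouched.

Step 14
Reactants: 19 isopropenyl tetracycle
Product: 20 (S)-tetracycle bearing C(CH3)2–O–O–SiEt3 on the ring-D stereocentre (5-hydroxy, 7-methoxy, 6-alkenyl, C4' triisopropylsilyl ether)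
Conditions: Co(acac)2 (10 mol %), O2 (1 atm), Et3SiH (2 equiv), ClCH2CH2Cl, rt
Reagents that add atoms: dioxygen, O=O; triethylsilane, CC[SiH](CC)CC
Why: Isayama–Mukaiyama silylperoxidation, in which a cobalt hydride transfers a hydrogen atom to the terminal carbon of the 1,1-disubstituted alkene and the tertiary radical is trapped by O2 and silylated (Markovnikov), the hindered 1,2-disubstituted styrenyl alkene being a much poorer hydrogen-atom acceptor and no stereocentre being formed.

Step 15
Reactants: 20 triethylsilyl peroxide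
Product: 21 CNP0171472.1
Conditions: HF·pyridine, pyridine, THF, 0 °C to rt
Reagents that add atoms: none
Why: Fluoride-mediated desilylation cleaves the O–Si bonds of the silyl peroxide and of the aryl silyl ether without reducing the O–O bond or touching the alkene, giving the hydroperoxide and the free C4' phenol.

**Compound list**

1 | 5-methylhex-4-enoic acid | CC(C)=CCCC(=O)O | starting material
2 | tert-butyl 5-methylhex-4-enoate | CC(C)=CCCC(=O)OC(C)(C)C | intermediate
3 | tert-butyl 3-[(2R)-3,3-dimethyloxiran-2-yl]propanoate | CC(C)(C)OC(=O)CC[C@H]1OC1(C)C | intermediate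
4 | methyl 2,4-dihydroxybenzoate | COC(=O)c1ccc(O)cc1O | starting material
5 | methyl 2-hydroxy-4-(triisopropylsilyloxy)benzoate | COC(=O)c1ccc(O[Si](C(C)C)(C(C)C)C(C)C)cc1O | intermediate
6 | tert-butyl (4S)-5-hydroxy-4-[2-(methoxycarbonyl)-5-(triisopropylsilyloxy)phenoxy]-5-methylhexanoate | COC(=O)c1ccc(O[Si](C(C)C)(C(C)C)C(C)C)cc1O[C@@H](CCC(=O)OC(C)(C)C)C(C)(C)O | intermediate
7 | tert-butyl (4S)-4-[2-(methoxycarbonyl)-5-(triisopropylsilyloxy)phenoxy]-5-methyl-5-(triethylsilyloxy)hexanoate | COC(=O)c1ccc(O[Si](C(C)C)(C(C)C)C(C)C)cc1O[C@@H](CCC(=O)OC(C)(C)C)C(C)(C)O[Si](CC)(CC)CC | intermediate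
8 | tert-butyl (2S)-5-oxo-2-[2-(triethylsilyloxy)propan-2-yl]-8-(triisopropylsilyloxy)-2,3,4,5-tetrahydro-1-benzoxepine-4-carboxylate (C4 epimers, enol tautomer) | CC(C)(C)OC(=O)C1C[C@@H](C(C)(C)O[Si](CC)(CC)CC)Oc2cc(O[Si](C(C)C)(C(C)C)C(C)C)ccc2C1=O | intermediate
9 | tert-butyl (2S)-2-[2-(triethylsilyloxy)propan-2-yl]-5-(trifluoromethanesulfonyloxy)-8-(triisopropylsilyloxy)-2,3-dihydro-1-benzoxepine-4-carboxylate | FC(F)(F)S(=O)(=O)OC1=C(C(=O)OC(C)(C)C)C[C@@H](C(C)(C)O[Si](CC)(CC)CC)Oc2cc(O[Si](C(C)C)(C(C)C)C(C)C)ccc21 | intermediate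
10 | 4-bromo-3,5-dimethoxyphenol | COc1cc(O)cc(OC)c1Br | starting material
11 | tert-butyl (2S)-5-(4-bromo-3,5-dimethoxyphenoxy)-2-[2-(triethylsilyloxy)propan-2-yl]-8-(triisopropylsilyloxy)-2,3-dihydro-1-benzoxepine-4-carboxylate | COc1cc(OC2=C(C(=O)OC(C)(C)C)C[C@@H](C(C)(C)O[Si](CC)(CC)CC)Oc3cc(O[Si](C(C)C)(C(C)C)C(C)C)ccc32)cc(OC)c1Br | intermediate
12 | (2S)-5-(4-bromo-3,5-dimethoxyphenoxy)-2-(2-hydroxypropan-2-yl)-8-(triisopropylsilyloxy)-2,3-dihydro-1-benzoxepine-4-carboxylic acid (key-step precursor) | COc1cc(OC2=C(C(=O)O)C[C@@H](C(C)(C)O)Oc3cc(O[Si](C(C)C)(C(C)C)C(C)C)ccc32)cc(OC)c1Br | intermediate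
13 | mixed carboxylic trifluoroacetic anhydride of 12 with the tertiary hydroxyl trifluoroacetylated | COc1cc(OC2=C(C(=O)OC(=O)C(F)(F)F)C[C@@H](C(C)(C)OC(=O)C(F)(F)F)Oc3cc(O[Si](C(C)C)(C(C)C)C(C)C)ccc32)cc(OC)c1Br | intermediate
14 | tertiary trifluoroacetate of tetracycle 15 | COc1cc2oc3c(c(=O)c2c(OC)c1Br)C[C@@H](C(C)(C)OC(=O)C(F)(F)F)Oc1cc(O[Si](C(C)C)(C(C)C)C(C)C)ccc1-3 | intermediate
15 | (S)-6-bromo-5,7-dimethoxy-4'-(triisopropylsilyloxy)flavone with ring D bridge C3–CH2–CH[C(CH3)2OH]–O–C2' (key-step product) | COc1cc2oc3c(c(=O)c2c(OC)c1Br)C[C@@H](C(C)(C)O)Oc1cc(O[Si](C(C)C)(C(C)C)C(C)C)ccc1-3 | intermediate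
16 | (E)-3-methylbut-1-enylboronic acid pinacol ester | CC(C)/C=C/B1OC(C)(C)C(C)(C)O1 | starting material
17 | 5,7-dimethoxy-6-[(E)-3-methylbut-1-enyl] analogue of 15 | COc1cc2oc3c(c(=O)c2c(OC)c1/C=C/C(C)C)C[C@@H](C(C)(C)O)Oc1cc(O[Si](C(C)C)(C(C)C)C(C)C)ccc1-3 | intermediate
18 | 5-hydroxy-7-methoxy-6-[(E)-3-methylbut-1-enyl] tetracycle with the tertiary carbinol | COc1cc2oc3c(c(=O)c2c(O)c1/C=C/C(C)C)C[C@@H](C(C)(C)O)Oc1cc(O[Si](C(C)C)(C(C)C)C(C)C)ccc1-3 | intermediate
19 | isopropenyl tetracycle (S) | COc1cc2oc3c(c(=O)c2c(O)c1/C=C/C(C)C)C[C@@H](C(C)=C)Oc1cc(O[Si](C(C)C)(C(C)C)C(C)C)ccc1-3 | intermediate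
20 | triethylsilyl peroxide of the target with the C4' triisopropylsilyl ether | COc1cc2oc3c(c(=O)c2c(O)c1/C=C/C(C)C)C[C@@H](C(C)(C)OO[Si](CC)(CC)CC)Oc1cc(O[Si](C(C)C)(C(C)C)C(C)C)ccc1-3 | intermediate
21 | CNP0171472.1: (S)-5,4'-dihydroxy-7-methoxy-6-[(E)-3-methylbut-1-enyl]flavone with ring D bridge C3–CH2–CH[C(CH3)2OOH]–O–C2' | COc1cc2oc3c(c(=O)c2c(O)c1/C=C/C(C)C)C[C@@H](C(C)(C)OO)Oc1cc(O)ccc1-3 | target

**Step count and risks**

Total step count: 15. Longest linear sequence: 14 steps (steps 1, 2 and 4–15; step 3 is a one-step branch).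

Steps most likely to fail:

1. Step 4. The SN2 attack of a hydrogen-bonded, ester-deactivated phenoxide on a neopentyl-type epoxide carbon may be slow, and the heating it needs may cause loss or transfer of the aryl silyl group. The fallback sets out from 3 and comes back to the route at 8. Epoxide 3 would be opened with commercial methyl 4-(benzyloxy)-2-hydroxybenzoate (COC(=O)c1ccc(OCc2ccccc2)cc1O; NaH or Cs2CO3, DMF, 110 °C), where no silyl group is at risk, to give tert-butyl (4S)-4-[5-(benzyloxy)-2-(methoxycarbonyl)phenoxy]-5-hydroxy-5-methylhexanoate F1. Silylation as in step 5 would give its triethylsilyl ether F2, and Dieckmann closure as in step 6 the benzyl-protected β-keto ester F3. Hydrogenolysis (H2, Pd/C, EtOAc) would give the 8-hydroxy β-keto ester F4, and i-Pr3SiCl/imidazole would then give 8.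

2. Step 8. Oxidative addition into the aryl bromide of 10 or of the product (oligomeric diaryl ethers, debromination) may compete, as may cleavage of the triflate at sulfur by phenoxide. The fallback sets out from 9 and comes back at 11, and it inverts the polarity of the vinyl partner. Miyaura borylation of 9 (PdCl2(dppf), bis(pinacolato)diboron, KOAc, dioxane, 80 °C), run before any aryl bromide is present, would give the ring-D alkenyl pinacol boronate F5. Chan–Lam coupling of F5 with 10 (Cu(OAc)2, Et3N, 4 Å molecular sieves, air, CH2Cl2, rt), which leaves aryl bromides untouched, would give 11.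

3. Step 14. Hydrogen-atom transfer may also reach the styrenyl alkene, giving over-peroxidation. The fallback sets out from 15 and comes back at 21, with the peroxide installed while the molecule holds only one alkene.
   - Cleavage of the C5 methyl ether of 15 (MgI2·OEt2) would give the 6-bromo-5-hydroxy carbinol F6.
   - Burgess dehydration would give the 6-bromo isopropenyl compound F7.
   - The Co(acac)2/O2/Et3SiH reaction would give the 6-bromo triethylsilyl peroxide F8.
   - A silyl peroxide is not expected to survive phosphine-ligated palladium and aqueous base, so it would be cleaved (HCl cat., MeOH, 0 °C) to the 6-bromo hydroperoxide F9.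
   - 2-Methoxypropene/PPTS would mask F9 as the 2-methoxyprop-2-yl peroxyketal F10, a peroxide type that tolerates palladium cross-coupling.
   - Suzuki coupling with 16 (catalyst of step 11, THF/H2O, 60–70 °C) would give the 6-alkenyl peroxyketal F11.
   - HF·pyridine in THF/MeOH would remove the ketal and the aryl silyl ether to give 21.

**Further compounds**

F1 | step 4 | tert-butyl (4S)-4-[5-(benzyloxy)-2-(methoxycarbonyl)phenoxy]-5-hydroxy-5-methylhexanoate | COC(=O)c1ccc(OCc2ccccc2)cc1O[C@@H](CCC(=O)OC(C)(C)C)C(C)(C)O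
F2 | step 4 | tert-butyl (4S)-4-[5-(benzyloxy)-2-(methoxycarbonyl)phenoxy]-5-methyl-5-(triethylsilyloxy)hexanoate | COC(=O)c1ccc(OCc2ccccc2)cc1O[C@@H](CCC(=O)OC(C)(C)C)C(C)(C)O[Si](CC)(CC)CC
F3 | step 4 | tert-butyl (2S)-8-(benzyloxy)-5-oxo-2-[2-(triethylsilyloxy)propan-2-yl]-2,3,4,5-tetrahydro-1-benzoxepine-4-carboxylate | CC(C)(C)OC(=O)C1C[C@@H](C(C)(C)O[Si](CC)(CC)CC)Oc2cc(OCc3ccccc3)ccc2C1=O
F4 | step 4 | tert-butyl (2S)-8-hydroxy-5-oxo-2-[2-(triethylsilyloxy)propan-2-yl]-2,3,4,5-tetrahydro-1-benzoxepine-4-carboxylate | CC(C)(C)OC(=O)C1C[C@@H](C(C)(C)O[Si](CC)(CC)CC)Oc2cc(O)ccc2C1=O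
F5 | step 8 | tert-butyl (2S)-5-(4,4,5,5-tetramethyl-1,3,2-dioxaborolan-2-yl)-2-[2-(triethylsilyloxy)propan-2-yl]-8-(triisopropylsilyloxy)-2,3-dihydro-1-benzoxepine-4-carboxylate | CC1(C)OB(OC1(C)C)C1=C(C(=O)OC(C)(C)C)C[C@@H](C(C)(C)O[Si](CC)(CC)CC)Oc2cc(O[Si](C(C)C)(C(C)C)C(C)C)ccc21
F6 | step 14 | 6-bromo-5-hydroxy-7-methoxy tetracycle with the tertiary carbinol and the C4' triisopropylsilyl ether | COc1cc2oc3c(c(=O)c2c(O)c1Br)C[C@@H](C(C)(C)O)Oc1cc(O[Si](C(C)C)(C(C)C)C(C)C)ccc1-3
F7 | step 14 | 6-bromo-5-hydroxy-7-methoxy isopropenyl tetracycle | COc1cc2oc3c(c(=O)c2c(O)c1Br)C[C@@H](C(C)=C)Oc1cc(O[Si](C(C)C)(C(C)C)C(C)C)ccc1-3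
F8 | step 14 | 6-bromo-5-hydroxy-7-methoxy tetracycle with the triethylsilyl peroxide | COc1cc2oc3c(c(=O)c2c(O)c1Br)C[C@@H](C(C)(C)OO[Si](CC)(CC)CC)Oc1cc(O[Si](C(C)C)(C(C)C)C(C)C)ccc1-3
F9 | step 14 | 6-bromo-5-hydroxy-7-methoxy tetracycle with the free hydroperoxide and the C4' triisopropylsilyl ether | COc1cc2oc3c(c(=O)c2c(O)c1Br)C[C@@H](C(C)(C)OO)Oc1cc(O[Si](C(C)C)(C(C)C)C(C)C)ccc1-3
F10 | step 14 | 6-bromo-5-hydroxy-7-methoxy tetracycle with the 2-methoxyprop-2-yl peroxyketal | COc1cc2oc3c(c(=O)c2c(O)c1Br)C[C@@H](C(C)(C)OOC(C)(C)OC)Oc1cc(O[Si](C(C)C)(C(C)C)C(C)C)ccc1-3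
F11 | step 14 | 6-[(E)-3-methylbut-1-enyl]-5-hydroxy-7-methoxy tetracycle with the 2-methoxyprop-2-yl peroxyketal and the C4' triisopropylsilyl ether | COc1cc2oc3c(c(=O)c2c(O)c1/C=C/C(C)C)C[C@@H](C(C)(C)OOC(C)(C)OC)Oc1cc(O[Si](C(C)C)(C(C)C)C(C)C)ccc1-3
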